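# Proposed synthesis of (2S,3S,3aR)-3a-allyl-5-methoxy-3-methyl-2-(3,4,5-trimethoxyphenyl)-3,3a-dihydrobenzofuran-6(2H)-one (26)

Benzofuran numbering (O1, C2, C3, C3a, C4–C7, C7a) is used for the target atoms throughout.

## The problem

Target 26 is a tetrahydrofuran ring (O1, C2, C3, C3a, C7a) fused through the C3a–C7a bond to a cross-conjugated 2-methoxycyclohexa-2,5-dienone (C3a, C4=C5(OMe), C6=O, C7=C7a). Three contiguous stereocentres must be delivered as one enantiomer: C2 (S, aryl), C3 (S, methyl) and the quaternary C3a (R, allyl), with aryl and methyl trans and methyl and allyl cis. C2 and C3 form an anti crotylation pattern and can be set together by a chiral catalyst. C3a cannot be set that way and must be derived from them; its only close director is the small C3 methyl group, while the larger C2 aryl group lies on the opposite face. Four different carbon branches meet at C3a, so the bond that creates this centre decides the route. The reagents are limited by the terminal allyl alkene (radicals, electrophiles, palladium) and by the electron-rich benzylic ether at C2 (Lewis acids, one-electron oxidants). The finished 4-allyl-cyclohexadienone is a vinylogous ester prone to acid- or heat-induced allyl migration, so it should appear only at the end and under mild conditions. The enabling feature is that C7a carries O1 and is bonded to C3a: in a 2,3-dihydrofuran these atoms form a trisubstituted enol ether whose β-carbon is the carbon that must become quaternary. A ketene adds across it with fixed regiochemistry, its carbonyl carbon (future C6) going to C3a and its other carbon (future C7) to C7a, and the strain of the resulting cyclobutanone can then drive the insertion of C4 and C5.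

## Retrosynthesis

**26 to 24 to 22.** No carbon–carbon bond is cut first. The two ring double bonds are removed, C4=C5 to reach the vinylogous ester 24 and C7=C7a to reach the saturated methoxy ketone 22. This keeps the acid- and heat-sensitive allyl dienone out of the route until the last step. The C6 carbonyl of 22 is flanked by C5 and C7, so it can direct both dehydrogenations. The order is not critical because both are needed, and once one is in place the quaternary C3a leaves only one enolisable position. Carrying the C7=C7a unsaturation through from an earlier stage (by keeping a chlorine at C7) would expose an α-chloro cyclobutanone to an organolithium and is rejected. The forward steps must be mild dehydrogenations that spare the allyl group.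

**22 to 21 to 18 and 19.** In 22 the C3a–C4 bond is cut and C3a is reconnected to C6, which contracts the cyclohexanone to the cyclobutanol 21. Cutting C5–C6 of 21 gives cyclobutanone 18 and the lithio reagent 20, made from methyl vinyl ether 19. This single two-carbon unit carries C4, C5 and the methoxy group, so the oxygen is placed without later choice between C5 and C7. Two successive one-carbon homologations, or an unoxygenated vinyl unit, would reopen that choice. The forward ring expansion must break C3a–C6 rather than C6–C7 (tertiary against primary radical), reclose on C4 in the 6-endo mode, and restore C3a with the configuration imposed by cis fusion to C7a.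

**18 to 17 to 14 and 16.** This is the key disconnection. Removing the two chlorines' replacement hydrogens leads to dichlorocyclobutanone 17, and cutting C3a–C6 and C7–C7a of 17 gives the dihydrofuran 14 and dichloroketene 16, made in the flask from trichloroacetyl chloride 15. Against the neighbouring options, which create C3a by alkylating a crowded lactone enolate, the cycloaddition forms the quaternary centre and the C7–C7a bond together, with regiochemistry fixed by the polarity of the enol ether. Precursor 14 has only two stereocentres and no quaternary carbon. The forward reaction must select the enol ether over the allyl alkene and the face anti to the C3 methyl group.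

**14 to 12 to 11 to 8 and 9.** The C7a=C3a double bond of 14 is traced to dehydration of lactol 12, which comes from lactone 11 by partial reduction. Cutting the C3a–CH2 bond of 11 gives lactone 8 and allyl bromide 9. The lactone carbonyl carbon is C7a at a convenient oxidation level and its α-carbon is C3a, where the allyl group is needed. The configuration created in the allylation is irrelevant because that carbon becomes sp2 in 14.

**8 to 6 to 4 to 1 and 2.** Lactone 8 is opened to diol 6, which comes from the homoallylic alcohol 4 by anti-Markovnikov hydration. Cutting C2–C3 of 4 gives 3,4,5-trimethoxybenzaldehyde 1 and the (E)-crotylboronate 2. This one bond formation sets both C2 and C3 and their anti relationship, which no later step touches. The forward reaction needs a catalyst that fixes the absolute sense.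

## Roads not taken

**Alternative 1:** The cut removes C3a–C7a and the C4=C5 double bond together. It leads to the open-chain aldehyde A2, in which the C2 oxygen already carries C7a=C7–C6(=O)–C5H2(OMe) as a β-alkoxy enone and C3a is the α-carbon of the C4 aldehyde. In the forward step a primary ammonium carboxylate would form the enamine of the α-branched aldehyde. The enamine would close the tetrahydrofuran by 5-exo Michael addition to C7a, creating the quaternary centre, and the aldehyde would then condense with the C5 methylene to give A1. A1 is one dehydrogenation (C7–C7a) short of the target.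
- Merits: both rings and the C4=C5 bond form in one flask without an oxidant, no photochemistry is needed, and the endgame is about three steps shorter than in the chosen plan.
- Weak points: a β-alkoxy enone is a deactivated acceptor and an α,α-disubstituted enamine a hindered donor. The Michael adduct is a β-alkoxy ketone that can revert by elimination. The enamine face is chosen in a five-membered transition state where the C3 methyl and C2 aryl groups act in opposite directions, so C3a control is no better founded than in the cycloaddition. A2 joins an epimerisable aldehyde to a hydrolysis-prone vinylogous ester, which makes its preparation the long part of that road.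
- Comparison: after its key step this road is shorter, and that is conceded. The chosen plan sets against it a quaternary-centre-forming step of unquestioned regiochemistry and a robust precursor, 14.

**Alternative 2:** The cut removes C3a–C4 and C7–C7a. It leads to the allyl lactone that is compound 11 of the chosen route and to the enone A4. In the forward step the potassium enolate of 11 would add to A4, the methyl ketone enolate would attack the lactone carbonyl, and acidic work-up would close the enol ether to give A3, which is the same compound as 24.
- Merits: A3 is reached from 11 in one operation where the chosen plan needs seven steps. The new bond at C3a forms by enolate alkylation anti to the adjacent methyl group, a more dependable source of the C3a configuration than the facial selectivity of a cycloaddition.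
- Weak points: the donor is a fully substituted enolate and A4 is an electron-rich, polymerisation-prone acceptor, so the Michael step should be slow and reversible. The methyl ketone must then enolise at the methyl group rather than at the methoxy-bearing carbon and attack a lactone carbonyl next to the new quaternary centre. Three consecutive events at a congested centre must all succeed in one flask.
- Comparison: on paper this road is shorter and better in stereocontrol. The chosen plan sets against it bond-forming steps that each have a close model on the same functional-group pattern and can be optimised one at a time. The annulation is kept as the fallback from 11 if the cycloaddition fails.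

**Alternative 3:** The cut is made at C3–CH3 and C3a–C4 and leads to the butenolide A6, which has a single stereocentre. In the forward step a methyl cuprate would add to C3 anti to the C2 aryl group, and the lactone enolate would be trapped at C3a by formaldehyde A7 anti to the new methyl group, giving A5 with all three stereocentres.
- Merits: the best stereocontrol of the four plans, each new centre being set by its neighbour in a rigid five-membered ring, and the simplest chiral starting material.
- Weak points: A5 holds only C4 of the six-membered ring. C5, C6 and C7 must still be added and the lactone carbonyl (C7a) turned into an enol-ether carbon, a sequence at least as long as the endgame chosen here. Trapping cuprate-derived enolates with A7 is capricious, and the β-hydroxy lactone can undergo retro-aldol cleavage.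
- Comparison: this road is superior in control of C3a. The chosen plan sets against it convergence: C6 and C7 arrive in the step that creates C3a, and C4 and C5 in one further carbon–carbon bond-forming operation.

Key step: step 7

## Route

Assumption: the phosphoric acid-catalysed crotylboration is taken to follow its established sense, the (S)-configured catalyst giving the (1S,2S) alcohol from aromatic aldehydes; if the sense were opposite, the (R)-catalyst would be used with no other change.

Step 1
Reactants: 1 3,4,5-trimethoxybenzaldehyde; 2 (E)-crotylboronic acid pinacol ester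
Product: 4 (1S,2S)-2-methyl-1-(3,4,5-trimethoxyphenyl)but-3-en-1-ol, via pinacol borate ester 3 (not isolated)
Conditions: (S)-3,3'-bis(2,4,6-triisopropylphenyl)-1,1'-binaphthyl-2,2'-diyl hydrogen phosphate (5 mol%), toluene, −30 °C; aq. NaHCO3
Reagents that add atoms: none
Why: Chiral phosphoric acid-catalysed crotylboration of an aromatic aldehyde; the closed chair transition state turns the E geometry of 2 into the anti relationship of hydroxyl and methyl, and the catalyst bound to the boronate selects the aldehyde face, setting C2 and C3 as (S,S).

Step 2
Reactants: 4 (1S,2S)-2-methyl-1-(3,4,5-trimethoxyphenyl)but-3-en-1-ol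
Product: 6 (3S,4S)-3-methyl-4-(3,4,5-trimethoxyphenyl)butane-1,4-diol, via B-alkyl-9-BBN adduct 5 (not isolated)
Conditions: 9-BBN (excess), THF, 0 °C to rt; then NaOH, H2O2, 0 °C to rt
Reagents that add atoms: hydrogen peroxide, OO
Why: Anti-Markovnikov hydroboration–oxidation of the terminal alkene; 9-BBN is taken in excess because the free hydroxyl consumes part of it, and no stereocentre is touched.

Step 3
Reactants: 6 (3S,4S)-3-methyl-4-(3,4,5-trimethoxyphenyl)butane-1,4-diol
Product: 8 (4S,5S)-4-methyl-5-(3,4,5-trimethoxyphenyl)dihydrofuran-2(3H)-one, via lactol 7 (not isolated)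
Conditions: TEMPO (cat.), PhI(OAc)2, CH2Cl2, rt
Reagents that add atoms: none
Why: Oxoammonium-mediated oxidative lactonisation; the primary alcohol is oxidised selectively, the hydroxy aldehyde closes to lactol 7 and this is oxidised on to the γ-lactone, with aryl and methyl trans as fixed in step 1.

Step 4
Reactants: 8 (4S,5S)-4-methyl-5-(3,4,5-trimethoxyphenyl)dihydrofuran-2(3H)-one; 9 allyl bromide
Product: 11 (3S,4S,5S)-3-allyl-4-methyl-5-(3,4,5-trimethoxyphenyl)dihydrofuran-2(3H)-one, via lithium enolate 10 (not isolated)
Conditions: LiN(i-Pr)2, THF, −78 °C; then 9, −78 to −40 °C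
Reagents that add atoms: none
Why: Lactone enolate alkylation with an allylic halide; the allyl group should enter anti to the neighbouring methyl group, but this centre becomes sp2 in step 6, so its configuration is immaterial.

Step 5
Reactants: 11 (3S,4S,5S)-3-allyl-4-methyl-5-(3,4,5-trimethoxyphenyl)dihydrofuran-2(3H)-one
Product: 12 (3S,4S,5S)-3-allyl-4-methyl-5-(3,4,5-trimethoxyphenyl)tetrahydrofuran-2-ol (anomers)
Conditions: i-Bu2AlH, CH2Cl2, −78 °C; aq. KNaC4H4O6
Reagents that add atoms: none
Why: Partial reduction of a lactone to the lactol; the tetrahedral aluminium alkoxide survives at low temperature until work-up, and the alkene is inert.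

Step 6
Reactants: 12 (3S,4S,5S)-3-allyl-4-methyl-5-(3,4,5-trimethoxyphenyl)tetrahydrofuran-2-ol (anomers)
Product: 14 (2S,3S)-4-allyl-3-methyl-2-(3,4,5-trimethoxyphenyl)-2,3-dihydrofuran, via anomeric mesylate 13 (not isolated)
Conditions: MsCl, Et3N, CH2Cl2, −20 °C to reflux; basic alumina filtration
Reagents that add atoms: none
Why: Lactol dehydration by mesylation–elimination; the anomeric mesylate ionises to the oxocarbenium ion, which can lose a proton only from the allyl-bearing carbon, giving the endocyclic enol ether C7a=C3a without touching C2 or C3.

Step 7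
Reactants: 14 (2S,3S)-4-allyl-3-methyl-2-(3,4,5-trimethoxyphenyl)-2,3-dihydrofuran; 15 trichloroacetyl chloride
Product: 17 (1R,3S,4S,5S)-5-allyl-7,7-dichloro-4-methyl-3-(3,4,5-trimethoxyphenyl)-2-oxabicyclo[3.2.0]heptan-6-one, via dichloroketene 16 (not isolated)
Conditions: Zn–Cu couple, Et2O/DME, 0 °C to rt, slow addition of 15
Reagents that add atoms: none
Why: Zn–Cu reduces 15 to dichloroketene 16, which adds to the enol ether of 14 in an asynchronous [2+2] cycloaddition, the closest known type being dichloroketene addition to dihydrofurans, dihydropyrans and glycals. The nucleophilic β-carbon C3a bonds first to the ketene carbonyl carbon, so C6 ends on C3a and the CCl2 carbon (C7) on the oxygen-bearing C7a; the developing oxocarbenium character at C7a fixes this regiochemistry. The four-membered ring closes by suprafacial addition across the ring alkene, so its fusion to the tetrahydrofuran is necessarily cis. The two new stereocentres C3a and C7a are set together, and their sense should be controlled by the C3 methyl group, which sits on the carbon next to the attacked C3a and shields its own face, so that C6 arrives anti to methyl and the allyl group ends syn to it. The C2 aryl group lies on the attacked face but is two atoms from C3a and close to the ring plane, so it is expected to count for less than the adjacent methyl. The step also needs chemoselectivity for the enol ether over the allyl alkene, which the far higher ketenophilicity of a trisubstituted enol ether and the slow addition of a near-stoichiometric amount of 15 should secure. DME binds the ZnCl2 formed and protects the acid-labile enol ether and the benzylic ether.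

Step 8
Reactants: 17 (1R,3S,4S,5S)-5-allyl-7,7-dichloro-4-methyl-3-(3,4,5-trimethoxyphenyl)-2-oxabicyclo[3.2.0]heptan-6-one
Product: 18 (1S,3S,4S,5S)-5-allyl-4-methyl-3-(3,4,5-trimethoxyphenyl)-2-oxabicyclo[3.2.0]heptan-6-one
Conditions: Zn dust, NH4Cl, MeOH, rt
Reagents that add atoms: none
Why: Reductive dechlorination of an α,α-dichlorocyclobutanone with zinc under buffered protic conditions, the standard second stage of dichloroketene methodology; the zinc enolate is protonated before it can expel the C7a oxygen, and the allyl group and stereocentres are untouched.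

Step 9
Reactants: 18 (1S,3S,4S,5S)-5-allyl-4-methyl-3-(3,4,5-trimethoxyphenyl)-2-oxabicyclo[3.2.0]heptan-6-one; 19 methyl vinyl ether
Product: 21 (1S,3S,4S,5S)-5-allyl-6-(1-methoxyvinyl)-4-methyl-3-(3,4,5-trimethoxyphenyl)-2-oxabicyclo[3.2.0]heptan-6-ol (C6 epimers), via 1-methoxyvinyllithium 20 (not isolated)
Conditions: 19, t-BuLi, THF, −78 to 0 °C; then 18, −78 °C; aq. NaHCO3
Reagents that add atoms: none
Why: 1,2-Addition of an α-alkoxyvinyllithium to a strained, highly electrophilic cyclobutanone; the new carbinol centre C6 returns to a carbonyl in step 10, so its configuration does not matter, and the non-acidic work-up preserves the enol ether.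

Step 10
Reactants: 21 (1S,3S,4S,5S)-5-allyl-6-(1-methoxyvinyl)-4-methyl-3-(3,4,5-trimethoxyphenyl)-2-oxabicyclo[3.2.0]heptan-6-ol (C6 epimers)
Product: 22 (2S,3S,3aS,7aS)-3a-allyl-5-methoxy-3-methyl-2-(3,4,5-trimethoxyphenyl)hexahydrobenzofuran-6(2H)-one (C5 epimers)
Conditions: [Ir(dF(CF3)ppy)2(5,5'-d(CF3)bpy)]PF6 (2 mol%), 2,4,6-collidine, 2,4,6-triisopropylbenzenethiol (20 mol%), CH2Cl2, blue LEDs, rt
Reagents that add atoms: none
Why: Alkoxy-radical two-carbon ring expansion of a 1-alkenylcycloalkanol under photocatalytic proton-coupled electron transfer (excited iridium photocatalyst as oxidant, collidine as base; dF(CF3)ppy is cyclometalated 2-(2,4-difluorophenyl)-5-(trifluoromethyl)pyridine and d(CF3)bpy is 5,5'-bis(trifluoromethyl)-2,2'-bipyridine). Strain-driven β-scission should cleave C3a–C6 to the tertiary C3a radical and an α-methoxy enone, 6-endo addition to the enone terminus C4 recloses the ring cis-fused so that C4 enters on the face of the C7a side chain and C3a regains its configuration, and the thiol returns a hydrogen atom to C5.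

Step 11
Reactants: 22 (2S,3S,3aS,7aS)-3a-allyl-5-methoxy-3-methyl-2-(3,4,5-trimethoxyphenyl)hexahydrobenzofuran-6(2H)-one (C5 epimers)
Product: 24 (2S,3S,3aS)-3a-allyl-5-methoxy-3-methyl-2-(3,4,5-trimethoxyphenyl)-3,3a,4,5-tetrahydrobenzofuran-6(2H)-one (C5 epimers), via trimethylsilyl enol ether 23 (not isolated)
Conditions: LiN(i-Pr)2, TMSCl, THF, −78 °C; then Pd(OAc)2, MeCN, rt
Reagents that add atoms: none
Why: Kinetic enolisation with internal TMSCl quench should take the non-oxygenated C7 methylene, and Saegusa–Ito oxidation (divalent palladium at C7, β-hydride elimination of H-7a) gives the vinylogous ester. Enolisation towards C5 would only reverse the order of the two dehydrogenations, since both are needed.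

Step 12
Reactants: 24 (2S,3S,3aS)-3a-allyl-5-methoxy-3-methyl-2-(3,4,5-trimethoxyphenyl)-3,3a,4,5-tetrahydrobenzofuran-6(2H)-one (C5 epimers)
Product: 26 (2S,3S,3aR)-3a-allyl-5-methoxy-3-methyl-2-(3,4,5-trimethoxyphenyl)-3,3a-dihydrobenzofuran-6(2H)-one, via trimethylsilyl dienol ether 25 (not isolated)
Conditions: LiN(i-Pr)2, TMSCl, THF, −78 °C; then Pd(OAc)2, MeCN, rt
Reagents that add atoms: none
Why: The vinylogous ester has one enolisable position, C5, because C3a is quaternary, so the cross-conjugated dienolate forms regiospecifically. Saegusa–Ito oxidation of its silyl ether places palladium at C5 and β-hydride elimination of a C4 hydrogen forms C4=C5, erasing the C5 stereocentre and completing the dienone at room temperature.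

## Compound list

1 | 3,4,5-trimethoxybenzaldehyde | O=Cc1cc(OC)c(OC)c(OC)c1 | starting material
2 | (E)-crotylboronic acid pinacol ester | C/C=C/CB1OC(C)(C)C(C)(C)O1 | starting material
3 | 2-{[(1S,2S)-2-methyl-1-(3,4,5-trimethoxyphenyl)but-3-en-1-yl]oxy}-4,4,5,5-tetramethyl-1,3,2-dioxaborolane | C=C[C@H](C)[C@H](OB1OC(C)(C)C(C)(C)O1)c1cc(OC)c(OC)c(OC)c1 | intermediate (not isolated)
4 | (1S,2S)-2-methyl-1-(3,4,5-trimethoxyphenyl)but-3-en-1-ol | C=C[C@H](C)[C@H](O)c1cc(OC)c(OC)c(OC)c1 | intermediate
5 | (1S,2S)-4-(9-borabicyclo[3.3.1]nonan-9-yl)-2-methyl-1-(3,4,5-trimethoxyphenyl)butan-1-ol | C1CCC2CCCC1B2CC[C@H](C)[C@H](O)c1cc(OC)c(OC)c(OC)c1 | intermediate (not isolated)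
6 | (3S,4S)-3-methyl-4-(3,4,5-trimethoxyphenyl)butane-1,4-diol | OCC[C@H](C)[C@H](O)c1cc(OC)c(OC)c(OC)c1 | intermediate
7 | (4S,5S)-4-methyl-5-(3,4,5-trimethoxyphenyl)tetrahydrofuran-2-ol (anomers) | OC1C[C@H](C)[C@@H](c2cc(OC)c(OC)c(OC)c2)O1 | intermediate (not isolated)
8 | (4S,5S)-4-methyl-5-(3,4,5-trimethoxyphenyl)dihydrofuran-2(3H)-one | O=C1C[C@H](C)[C@@H](c2cc(OC)c(OC)c(OC)c2)O1 | intermediate
9 | allyl bromide | C=CCBr | starting material
10 | lithium enolate of 8 | [Li]OC1=C[C@H](C)[C@@H](c2cc(OC)c(OC)c(OC)c2)O1 | intermediate (not isolated)
11 | (3S,4S,5S)-3-allyl-4-methyl-5-(3,4,5-trimethoxyphenyl)dihydrofuran-2(3H)-one (allyl trans to methyl) | C=CC[C@H]1[C@H](C)[C@@H](c2cc(OC)c(OC)c(OC)c2)OC1=O | intermediate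
12 | (3S,4S,5S)-3-allyl-4-methyl-5-(3,4,5-trimethoxyphenyl)tetrahydrofuran-2-ol (anomers) | C=CC[C@H]1[C@H](C)[C@@H](c2cc(OC)c(OC)c(OC)c2)OC1O | intermediate
13 | (3S,4S,5S)-3-allyl-4-methyl-5-(3,4,5-trimethoxyphenyl)tetrahydrofuran-2-yl methanesulfonate (anomers) | C=CC[C@H]1[C@H](C)[C@@H](c2cc(OC)c(OC)c(OC)c2)OC1OS(C)(=O)=O | intermediate (not isolated)
14 | (2S,3S)-4-allyl-3-methyl-2-(3,4,5-trimethoxyphenyl)-2,3-dihydrofuran (aryl and methyl trans) | C=CCC1=CO[C@H](c2cc(OC)c(OC)c(OC)c2)[C@H]1C | intermediate
15 | trichloroacetyl chloride | ClC(Cl)(Cl)C(=O)Cl | starting material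
16 | dichloroketene | O=C=C(Cl)Cl | intermediate (not isolated)
17 | (1R,3S,4S,5S)-5-allyl-7,7-dichloro-4-methyl-3-(3,4,5-trimethoxyphenyl)-2-oxabicyclo[3.2.0]heptan-6-one (cis-fused; cyclobutanone anti to methyl, syn to aryl) | C=CC[C@@]12C(=O)C(Cl)(Cl)[C@@H]1O[C@H](c1cc(OC)c(OC)c(OC)c1)[C@H]2C | intermediate
18 | (1S,3S,4S,5S)-5-allyl-4-methyl-3-(3,4,5-trimethoxyphenyl)-2-oxabicyclo[3.2.0]heptan-6-one | C=CC[C@@]12C(=O)C[C@@H]1O[C@H](c1cc(OC)c(OC)c(OC)c1)[C@H]2C | intermediate
19 | methyl vinyl ether | C=COC | starting material
20 | 1-methoxyvinyllithium | [Li]C(=C)OC | intermediate (not isolated)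
21 | (1S,3S,4S,5S)-5-allyl-6-(1-methoxyvinyl)-4-methyl-3-(3,4,5-trimethoxyphenyl)-2-oxabicyclo[3.2.0]heptan-6-ol (C6 epimers) | C=CC[C@@]12C(O)(C(=C)OC)C[C@@H]1O[C@H](c1cc(OC)c(OC)c(OC)c1)[C@H]2C | intermediate
22 | (2S,3S,3aS,7aS)-3a-allyl-5-methoxy-3-methyl-2-(3,4,5-trimethoxyphenyl)hexahydrobenzofuran-6(2H)-one (cis-fused; C5 epimers) | C=CC[C@@]12CC(OC)C(=O)C[C@@H]1O[C@H](c1cc(OC)c(OC)c(OC)c1)[C@H]2C | intermediate
23 | 6-trimethylsilyloxy-6,7-ene (silyl enol ether of 22 towards C7) | C=CC[C@@]12CC(OC)C(O[Si](C)(C)C)=C[C@@H]1O[C@H](c1cc(OC)c(OC)c(OC)c1)[C@H]2C | intermediate (not isolated)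
24 | (2S,3S,3aS)-3a-allyl-5-methoxy-3-methyl-2-(3,4,5-trimethoxyphenyl)-3,3a,4,5-tetrahydrobenzofuran-6(2H)-one (C5 epimers) | C=CC[C@@]12CC(OC)C(=O)C=C1O[C@H](c1cc(OC)c(OC)c(OC)c1)[C@H]2C | intermediate
25 | 6-trimethylsilyloxy-5,6:7,7a-diene (silyl dienol ether of 24) | C=CC[C@@]12CC(OC)=C(O[Si](C)(C)C)C=C1O[C@H](c1cc(OC)c(OC)c(OC)c1)[C@H]2C | intermediate (not isolated)
26 | (2S,3S,3aR)-3a-allyl-5-methoxy-3-methyl-2-(3,4,5-trimethoxyphenyl)-3,3a-dihydrobenzofuran-6(2H)-one | C=CC[C@@]12C=C(OC)C(=O)C=C1O[C@H](c1cc(OC)c(OC)c(OC)c1)[C@H]2C | target

## Step count and least certain steps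

Total: 12 steps. Longest linear sequence: 12 steps (1 to 26).

**Step 7 (key step).** The most likely failure is insufficient facial discrimination: the ketene may approach syn to the small C3 methyl group and anti to the larger C2 aryl group, which would lead into the series epimeric at C3a and C7a. Lesser risks are a competing cycloaddition at the allyl alkene if excess ketene builds up, and acid-induced oligomerisation of the enol ether by ZnCl2. The fallback gives up the cycloaddition and sets out from lactone 11. Deprotonation with KN(SiMe3)2 and Michael addition to 3-methoxybut-3-en-2-one A4 should give the keto lactone F1, with the new C3a–C4 bond anti to the methyl group. KOt-Bu in THF should then close C7–C7a by attack of the methyl ketone enolate on the lactone carbonyl, giving the hydroxy dione F2, and p-TsOH in toluene with removal of water should cyclodehydrate this to 24, where the route is rejoined at step 12.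

**Step 10.** The most likely failures are one-electron oxidation of the trimethoxyphenyl ring or the enol ether in place of O–H activation, a collidinium-promoted semipinacol shift of the 1-methoxyvinyl carbinol, and slow hydrogen-atom return to the stabilised C5 radical, which would allow its 5-exo capture by the allyl group. The fallback removes the enol ether and sets out from cyclobutanone 18. CH2=CHMgBr should give the vinyl carbinol F3, and the same photocatalytic conditions, now on an unsubstituted vinyl carbinol with an ordinary α-keto radical, should give the saturated ketone F4. Double dehydrogenation with IBX in DMSO should give the dienone F5. Nucleophilic epoxidation with H2O2 and NaOH should attack only the C4=C5 enone, giving the epoxy ketone F6. NaOMe in MeOH should open the epoxide at C5 and eliminate water to give 26 directly.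

**Step 12.** The most likely failures are protodesilylation back to 24 in place of palladation of the electron-rich, fully substituted dienol ether, diversion of palladium by the allyl alkene, and acid-promoted allyl migration in the product from the acetic acid released. The fallback sets out from 24. The lithium dienolate (LiN(i-Pr)2, THF, −78 °C) is trapped with PhSeCl to give the 5-phenylselanyl ketone F7. Oxidation with H2O2 and pyridine in CH2Cl2 at 0 °C gives the selenoxide F8, which should undergo syn-elimination towards C4, the only carbon with a β-hydrogen, to give 26.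

**Step 6.** The most likely failures are capture of the oxocarbenium ion by chloride or by a second lactol molecule in place of proton loss, and hydrolysis of the acid-labile enol ether on work-up or chromatography. The fallback sets out from lactol 12. PhSH and BF3·OEt2 in CH2Cl2 at −78 °C should give the phenylthio acetal F9, and mCPBA at −78 °C the sulfoxide F10. Heating F10 in toluene with Et3N should bring about neutral syn-elimination to 14.

## Further compounds

F1 | step 7 | (3S,4S,5S)-3-allyl-3-(2-methoxy-3-oxobutyl)-4-methyl-5-(3,4,5-trimethoxyphenyl)dihydrofuran-2(3H)-one (epimers at the methoxy carbon) | C=CC[C@@]1(CC(OC)C(C)=O)C(=O)O[C@H](c2cc(OC)c(OC)c(OC)c2)[C@H]1C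
F2 | step 7 | 4-allyl-4-[(1S,2S)-1-hydroxy-1-(3,4,5-trimethoxyphenyl)propan-2-yl]-6-methoxycyclohexane-1,3-dione (epimers at the methoxy carbon) | C=CC[C@]1(CC(OC)C(=O)CC1=O)[C@H](C)[C@H](O)c1cc(OC)c(OC)c(OC)c1
F3 | step 10 | (1S,3S,4S,5S)-5-allyl-4-methyl-3-(3,4,5-trimethoxyphenyl)-6-vinyl-2-oxabicyclo[3.2.0]heptan-6-ol (C6 epimers) | C=CC[C@@]12C(O)(C=C)C[C@@H]1O[C@H](c1cc(OC)c(OC)c(OC)c1)[C@H]2C
F4 | step 10 | 3a-allyl-3-methyl-2-(3,4,5-trimethoxyphenyl)hexahydrobenzofuran-6(2H)-one (cis-fused) | C=CC[C@@]12CCC(=O)C[C@@H]1O[C@H](c1cc(OC)c(OC)c(OC)c1)[C@H]2C
F5 | step 10 | 3a-allyl-3-methyl-2-(3,4,5-trimethoxyphenyl)-3,3a-dihydrobenzofuran-6(2H)-one | C=CC[C@@]12C=CC(=O)C=C1O[C@H](c1cc(OC)c(OC)c(OC)c1)[C@H]2C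
F6 | step 10 | 4,5-epoxide of F5 (epoxide epimers) | C=CC[C@@]12C3OC3C(=O)C=C1O[C@H](c1cc(OC)c(OC)c(OC)c1)[C@H]2C
F7 | step 12 | 3a-allyl-5-methoxy-3-methyl-5-(phenylselanyl)-2-(3,4,5-trimethoxyphenyl)-3,3a,4,5-tetrahydrobenzofuran-6(2H)-one (C5 epimers) | C=CC[C@@]12CC(OC)([Se]c3ccccc3)C(=O)C=C1O[C@H](c1cc(OC)c(OC)c(OC)c1)[C@H]2C
F8 | step 12 | selenoxide of F7 | C=CC[C@@]12CC(OC)([Se](=O)c3ccccc3)C(=O)C=C1O[C@H](c1cc(OC)c(OC)c(OC)c1)[C@H]2C
F9 | step 6 | (3S,4S,5S)-3-allyl-4-methyl-2-(phenylthio)-5-(3,4,5-trimethoxyphenyl)tetrahydrofuran (anomers) | C=CC[C@H]1[C@H](C)[C@@H](c2cc(OC)c(OC)c(OC)c2)OC1Sc1ccccc1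
F10 | step 6 | (3S,4S,5S)-3-allyl-4-methyl-2-(phenylsulfinyl)-5-(3,4,5-trimethoxyphenyl)tetrahydrofuran (diastereomers) | C=CC[C@H]1[C@H](C)[C@@H](c2cc(OC)c(OC)c(OC)c2)OC1S(=O)c1ccccc1
A1 | alternative 1 | 3a-allyl-5-methoxy-3-methyl-2-(3,4,5-trimethoxyphenyl)-3,3a,7,7a-tetrahydrobenzofuran-6(2H)-one | C=CC[C@@]12C=C(OC)C(=O)C[C@@H]1O[C@H](c1cc(OC)c(OC)c(OC)c1)[C@H]2C
A2 | alternative 1 | (3S,4S)-2-allyl-4-{[(E)-4-methoxy-3-oxobut-1-en-1-yl]oxy}-3-methyl-4-(3,4,5-trimethoxyphenyl)butanal (C2 epimers) | C=CCC(C=O)[C@H](C)[C@@H](c1cc(OC)c(OC)c(OC)c1)O/C=C/C(=O)COC
A3 | alternative 2 | 3a-allyl-5-methoxy-3-methyl-2-(3,4,5-trimethoxyphenyl)-3,3a,4,5-tetrahydrobenzofuran-6(2H)-one (C5 epimers; identical with 24) | C=CC[C@@]12CC(OC)C(=O)C=C1O[C@H](c1cc(OC)c(OC)c(OC)c1)[C@H]2C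
A4 | alternative 2 | 3-methoxybut-3-en-2-one | C=C(OC)C(C)=O
A5 | alternative 3 | (3R,4S,5S)-3-allyl-3-(hydroxymethyl)-4-methyl-5-(3,4,5-trimethoxyphenyl)dihydrofuran-2(3H)-one | C=CC[C@@]1(CO)C(=O)O[C@H](c2cc(OC)c(OC)c(OC)c2)[C@H]1C
A6 | alternative 3 | (S)-3-allyl-5-(3,4,5-trimethoxyphenyl)furan-2(5H)-one | C=CCC1=C[C@@H](c2cc(OC)c(OC)c(OC)c2)OC1=O
A7 | alternative 3 | formaldehyde | C=O
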